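## Retrosynthetic overview

1. Enabling feature: the benzene ring of the chromene (C4a, C5, C6, C7, C8, C8a) is a phloroglucinol. Oxygen on C5, C7 and C8a alternates with carbon substituents on C6, C8 and C4a, so the ring is the enol form of a folded tetraketide with 4-hydroxybenzoyl as starter unit. C6 is the central carbon of a β-diketone, and the C4a=C8a bond is shared with the 2H-pyran ring.
2. Key disconnection (biomimetic): C6–C(=O)Ar and C6–C5 are cut in one operation. This leads to aryl ester 11 and pyranopyranone 9, a lactone-masked triketide that already carries the pyran ring and the prenyl group; its 7-methyl carbon becomes C6.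
3. 9 comes from 5-prenyl triacetic acid lactone 6 and prenal (Knoevenagel/oxa-6π). 6 comes from methyl acetoacetate by γ-prenylation, γ-acetylation and lactonisation.
4. Ring order: 2-pyranone (temporary ring) first, 2H-pyran second, benzene ring last, built at the expense of the pyranone.

Key step: step 6

Remark on the chemistry: the target has no stereocentre and no stereogenic double bond. The single stereocentres of 5 and 14 are racemic, enolisable and disappear again. β-Dicarbonyl compounds are drawn in the keto form, n-BuLi and LDA are taken as commercial solutions, and every acidic quench is cold 1 M HCl.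

## Route

Step 1
Reactants: 1 methyl acetoacetate, 2 prenyl bromide
Product: 3 methyl 7-methyl-3-oxooct-6-enoate
Conditions: NaH (1.1 equiv), THF, 0 °C; n-BuLi (1.05 equiv), 0 °C; 2, 0 °C → rt; then 1 M HCl
Reagents that add atoms: none
Why: γ-Alkylation of a β-keto ester dianion, in which the last-formed and more basic C4 carbanion displaces the allylic bromide by SN2 while the C2 enolate stays untouched, and no stereocentre is formed.

Step 2
Reactants: 3 methyl 7-methyl-3-oxooct-6-enoate, 4 N-methoxy-N-methylacetamide
Product: 5 methyl 4-acetyl-7-methyl-3-oxooct-6-enoate (racemic)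
Conditions: LDA (2.2 equiv), THF, −78 → 0 °C; 4, −78 → 0 °C; then 1 M HCl
Reagents that add atoms: none
Why: γ-Acylation of the β-keto ester dianion in the manner of a Weinreb ketone synthesis, where the chelated tetrahedral adduct lasts until the quench and so shuts out over-addition and proton transfer from the acidic product; the new C4 stereocentre is racemic, enolisable and vanishes in step 3.

Step 3
Reactants: 5 methyl 4-acetyl-7-methyl-3-oxooct-6-enoate
Product: 6 4-hydroxy-6-methyl-5-(3-methylbut-2-enyl)-2H-pyran-2-one
Conditions: DBU (1.2 equiv), toluene, 90 °C; then 1 M HCl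
Reagents that add atoms: none
Why: Base-induced lactonisation of a 3,5-dioxo ester, in which the C5 enolate oxygen attacks the ester carbonyl in a 6-exo-trig closure and loss of methanol gives the conjugated 4-hydroxy-2-pyranone, whose salt formation with DBU drives the reaction.

Step 4
Reactants: 6 4-hydroxy-6-methyl-5-(3-methylbut-2-enyl)-2H-pyran-2-one, 7 3-methylbut-2-enal (prenal)
Product: 9 2,2,7-trimethyl-8-(3-methylbut-2-enyl)-2H,5H-pyrano[4,3-b]pyran-5-one, via 1-oxatriene 8 (not isolated)
Conditions: 7 (1.5 equiv), piperidine (20 mol %), AcOH (20 mol %), 4 Å MS, EtOAc, 80 °C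
Reagents that add atoms: none
Why: Formal [3+3] annulation (Knoevenagel condensation, then oxa-6π electrocyclisation), in which the iminium ion of 7 is attacked by C3 of 6, the only free nucleophilic carbon, and oxatriene 8 closes through the C4 oxygen so that the 2-pyranone is kept; the gem-dimethyl terminus favours the closed 2H-pyran and no stereocentre is formed.

Step 5
Reactants: 10 methyl 4-hydroxybenzoate
Product: 11 methyl 4-[(tert-butyldimethylsilyl)oxy]benzoate
Conditions: TBSCl (1.1 equiv), imidazole (2 equiv), DMF, rt
Reagents that add atoms: tert-butyldimethylsilyl chloride, CC(C)(C)[Si](C)(C)Cl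
Why: Standard imidazole-promoted silylation of a phenol, which removes the acidic proton and keeps the ester electrophilic for step 6.

Step 6
Reactants: 9 2,2,7-trimethyl-8-(3-methylbut-2-enyl)-2H,5H-pyrano[4,3-b]pyran-5-one, 11 methyl 4-[(tert-butyldimethylsilyl)oxy]benzoate
Product: 15 vismiaphenone E, via acylated pyranopyranone 12 (not isolated), via desilylated pyranopyranone 13 (not isolated), via ring-opened keto ester 14 (not isolated)
Conditions: (i) LDA (2.2 equiv), THF, −78 °C; 11 (1.2 equiv), −78 → 0 °C; (ii) NaOMe (6 equiv), MeOH, 65 °C, argon; then cold 1 M HCl to pH 4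
Reagents that add atoms: sodium methoxide, [Na+].[O-]C (its methoxy group stands only in intermediate 14 and leaves again on ring closure; none of it remains in 15)
Why: LDA removes a proton from the 7-methyl group, the only C–H conjugated with the C5 lactone carbonyl (C4a, C8 and C8a carry no hydrogen), and the trienolate attacks ester 11 in a vinylogous Claisen condensation that forms the C–C(=O)Ar bond and leaves 12 as its enolate, the second equivalent of base taking up the new acidic proton. Methoxide then cleaves the aryl silyl ether (13) and opens the lactone at C5 to ester 14, whose β-diketone carbon closes on the ester carbonyl in a 6-exo-trig Dieckmann (intramolecular Claisen) acyl substitution; loss of methoxide and two enolisations give the benzene ring, so methoxide is only a relay and ring atom O6 of 9 is exchanged for the former methyl carbon. The closest known reaction types are the acylation of 6-methyl-2-pyranone anions with aromatic esters and the alkoxide-induced conversion of 6-(2-oxoalkyl)-2-pyranones and 3,5,7-trioxo esters into acylphloroglucinols, which together copy the starter-unit condensation and the C6→C1 Claisen folding of the benzophenone polyketide pathway. The step needs Claisen instead of aldol (resorcylate) folding and an unambiguous placing of the pyran oxygen, and the 2H-pyran ring secures both: C4a is a fully substituted sp2 carbon and cannot serve as aldol donor, the endocyclic C4a=C8a bond holds the ester and the diketone arm cis, and O1 already sits on the carbon para to the acyl-bearing carbon with the prenyl group fixed on C8. Lactone opening and relactonisation are reversible, retro-Claisen cleavage is held back because the β-diketone is present as its enolate and the aryl ketone is deactivated by the para-phenoxide, and formation of the phloroglucinol phenoxide is the irreversible sink. No stereocentre is created, and the labile one of 14 is lost on aromatisation.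

## Compound list

1 | methyl acetoacetate | COC(=O)CC(C)=O | starting material
2 | prenyl bromide (1-bromo-3-methylbut-2-ene) | CC(C)=CCBr | starting material
3 | methyl 7-methyl-3-oxooct-6-enoate | COC(=O)CC(=O)CCC=C(C)C | intermediate
4 | N-methoxy-N-methylacetamide | CC(=O)N(C)OC | starting material
5 | methyl 4-acetyl-7-methyl-3-oxooct-6-enoate (racemic, labile stereocentre) | COC(=O)CC(=O)C(CC=C(C)C)C(C)=O | intermediate
6 | 4-hydroxy-6-methyl-5-(3-methylbut-2-enyl)-2H-pyran-2-one | CC1=C(CC=C(C)C)C(O)=CC(=O)O1 | intermediate
7 | 3-methylbut-2-enal (prenal) | CC(C)=CC=O | starting material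
8 | 6-methyl-5-(3-methylbut-2-enyl)-3-(3-methylbut-2-enylidene)pyran-2,4-dione, dienyl chain cis to the C4 carbonyl (not isolated) | CC1=C(CC=C(C)C)C(=O)/C(=C\C=C(C)C)C(=O)O1 | intermediate
9 | 2,2,7-trimethyl-8-(3-methylbut-2-enyl)-2H,5H-pyrano[4,3-b]pyran-5-one | CC1=C(CC=C(C)C)C2=C(C=CC(C)(C)O2)C(=O)O1 | intermediate
10 | methyl 4-hydroxybenzoate | COC(=O)c1ccc(O)cc1 | starting material
11 | methyl 4-[(tert-butyldimethylsilyl)oxy]benzoate | COC(=O)c1ccc(O[Si](C)(C)C(C)(C)C)cc1 | intermediate
12 | 7-{2-[4-(tert-butyldimethylsilyloxy)phenyl]-2-oxoethyl}-2,2-dimethyl-8-(3-methylbut-2-enyl)-2H,5H-pyrano[4,3-b]pyran-5-one (not isolated) | CC(C)=CCC1=C(CC(=O)c2ccc(O[Si](C)(C)C(C)(C)C)cc2)OC(=O)C2=C1OC(C)(C)C=C2 | intermediate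
13 | 7-[2-(4-hydroxyphenyl)-2-oxoethyl]-2,2-dimethyl-8-(3-methylbut-2-enyl)-2H,5H-pyrano[4,3-b]pyran-5-one (not isolated) | CC(C)=CCC1=C(CC(=O)c2ccc(O)cc2)OC(=O)C2=C1OC(C)(C)C=C2 | intermediate
14 | methyl 6-[1-(4-hydroxyphenyl)-7-methyl-1,3-dioxooct-6-en-4-yl]-2,2-dimethyl-2H-pyran-5-carboxylate (racemic, labile stereocentre; not isolated) | COC(=O)C1=C(C(CC=C(C)C)C(=O)CC(=O)c2ccc(O)cc2)OC(C)(C)C=C1 | intermediate
15 | vismiaphenone E, [5,7-dihydroxy-2,2-dimethyl-8-(3-methylbut-2-enyl)-2H-chromen-6-yl](4-hydroxyphenyl)methanone | CC(C)=CCc1c(O)c(C(=O)c2ccc(O)cc2)c(O)c2c1OC(C)(C)C=C2 | target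

## Step count and risks

Total step count: 6
Longest linear sequence: 5 (steps 1, 2, 3, 4, 6)

**Step 6.** The acylation may stall through proton transfer from the product to the lithiated pyranone. In the second stage the stabilised β-diketone enolate may close too slowly on the crowded, donor-substituted ester, so that relactonisation and cleavage of the diketone by methoxide take over.

The fallback builds the benzene ring first and the pyran last. It sets out from 5 and comes back at 15. Compound 5 is converted with LDA (4 equiv, THF, −78 → 0 °C) into its trianion, which is acylated at the terminal methyl group with 11. This gives methyl 7-[4-(tert-butyldimethylsilyloxy)phenyl]-4-(3-methylbut-2-enyl)-3,5,7-trioxoheptanoate F1. The electrophile of the ring closure is now an ordinary β-keto ester. NaOMe in MeOH should fold it in the Claisen mode, with loss of the silyl group, to (4-hydroxyphenyl)[2,4,6-trihydroxy-3-(3-methylbut-2-enyl)phenyl]methanone F2. Annulation of F2 with 7 (ethylenediammonium diacetate cat., toluene, reflux) proceeds by condensation at the one free ring carbon. Oxa-6π closure then runs through the hydroxyl para to the ketone, which is not tied up in a hydrogen bond, and leads to 15. The price is a separation if closure through an ortho hydroxyl competes.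

**Step 2.** Formation of the hindered secondary γ-carbanion may be incomplete, and proton exchange or O-acylation may consume the dianion.

The fallback uses carboxylation instead of acetylation, so the C1–C2 bond is made in place of C4–C5. It sets out from 2 and comes back at 6. Acetylacetone is C-alkylated with 2 (K2CO3, acetone, reflux) to 3-(3-methylbut-2-enyl)pentane-2,4-dione F3. Its dianion (LDA, 2.2 equiv, THF) is carboxylated with CO2 at a terminal methyl group, and the two methyl groups are equal by symmetry. This gives 4-acetyl-7-methyl-3-oxooct-6-enoic acid F4. Cyclodehydration with carbonyldiimidazole (THF, rt) gives 6.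

**Step 4.** Michael addition of a second molecule of 6 to the oxatriene may outrun the electrocyclisation, or conjugate addition to the enal may compete with the 1,2-condensation.

The fallback replaces the condensation by a sigmatropic route. It sets out from 6 and comes back at 9 by way of 8. Compound 6 is O-alkylated with 3-chloro-3-methylbut-1-yne (DBU, CuCl2 cat., MeCN, 0 °C) to 6-methyl-4-[(2-methylbut-3-yn-2-yl)oxy]-5-(3-methylbut-2-enyl)-2H-pyran-2-one F5. Heating (xylene, 140 °C) triggers a propargyl Claisen rearrangement to C3, since C5 is blocked. A [1,5]-hydrogen shift follows and releases 8 in low concentration with no free 6 present, and 8 closes to 9.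

## Further compounds

F1 | step 6 | methyl 7-[4-(tert-butyldimethylsilyloxy)phenyl]-4-(3-methylbut-2-enyl)-3,5,7-trioxoheptanoate | COC(=O)CC(=O)C(CC=C(C)C)C(=O)CC(=O)c1ccc(O[Si](C)(C)C(C)(C)C)cc1
F2 | step 6 | (4-hydroxyphenyl)[2,4,6-trihydroxy-3-(3-methylbut-2-enyl)phenyl]methanone | CC(C)=CCc1c(O)cc(O)c(C(=O)c2ccc(O)cc2)c1O
F3 | step 2 | 3-(3-methylbut-2-enyl)pentane-2,4-dione | CC(=O)C(CC=C(C)C)C(C)=O
F4 | step 2 | 4-acetyl-7-methyl-3-oxooct-6-enoic acid | CC(=O)C(CC=C(C)C)C(=O)CC(=O)O
F5 | step 4 | 6-methyl-4-[(2-methylbut-3-yn-2-yl)oxy]-5-(3-methylbut-2-enyl)-2H-pyran-2-one | CC1=C(CC=C(C)C)C(OC(C)(C)C#C)=CC(=O)O1
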